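**Retrosynthetic overview**

1. Target 21 ⇐ last-step hydroxyl-directed Sharpless epoxidation (C1–O/C10–O) of macrocyclic dienol 20 ⇐ desilylation of 19.
2. Ten-membered ring ⇐ ring-closing metathesis at C2=C3 of ester 18; C8 ester ⇐ Steglich acylation of alcohol 16 with (R)-2-methylbutanoic acid 17.
3. C7–C8 ⇐ Ni/Cr coupling of iodobutenolide 9 with dienal 15, which comes from propargyl alcohol 10 by allyl-carbomagnesiation/iodination, silylation, ozonolysis and Stille vinylation.
4. Butenolide ⇐ one-flask stannylcupration/formaldehyde aldol/lactonisation of ynoate 5, the ring being closed by the C6–O–C12 bond; C6 ⇐ Felkin addition to epoxy aldehyde 4; C4–C5 oxirane ⇐ Sharpless epoxidation of dienol 2 (from enynol 1).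
5. Ring order: C4–C5 oxirane → butenolide → ten-membered carbocycle → C1–C10 oxirane.

Assumption: atoms are labelled by germacrane numbering (ring C1–C10; C11/C12 = lactone α-carbon and carbonyl; C13 = CH2OAc; C14 = CH2OH; C15 = CH3). (R)-2-Methylbutanoic acid is bought as the single enantiomer.

**Route**

Step 1
Reactants: 1 (2Z)-3-methylpent-2-en-4-yn-1-ol
Product: 2 (2Z)-3-methylpenta-2,4-dien-1-ol
Conditions: H2 (1 atm, 1 equiv), Pd/CaCO3–Pb(OAc)2 (Lindlar), quinoline, EtOAc, 0 °C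
Reagents that add atoms: none
Why: Lindlar semihydrogenation (syn addition of H2 on poisoned Pd) stops at the alkene and converts only the terminal alkyne into the vinyl group later used for ring closure, with no stereocentre formed.

Step 2
Reactants: 2 (2Z)-3-methylpenta-2,4-dien-1-ol
Product: 3 [(2S,3R)-3-ethenyl-3-methyloxiran-2-yl]methanol
Conditions: Ti(OiPr)4 (10 mol%), L-(+)-diisopropyl tartrate (12 mol%), t-BuOOH, 4 Å MS, CH2Cl2, −20 °C
Reagents that add atoms: tert-butyl hydroperoxide CC(C)(C)OO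
Why: Sharpless asymmetric epoxidation oxidises only the olefin of the allylic alcohol, and L-(+)-tartrate delivers oxygen to the face that gives the (2S,3R)-oxirane (C5 S, C4 R), the cis relation of vinyl and CH2OH being inherited from the Z olefin.

Step 3
Reactants: 3 [(2S,3R)-3-ethenyl-3-methyloxiran-2-yl]methanol
Product: 4 (2R,3R)-3-ethenyl-3-methyloxirane-2-carbaldehyde
Conditions: Dess–Martin periodinane, pyridine, CH2Cl2, 0 °C
Reagents that add atoms: none
Why: Dess–Martin oxidation gives the aldehyde under buffered, non-epimerising conditions, the oxirane centres being untouched (the C2 label becomes R only through CIP priorities).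

Step 4
Reactants: 4 (2R,3R)-3-ethenyl-3-methyloxirane-2-carbaldehyde
Product: 5 methyl (4S)-4-[(2S,3R)-3-ethenyl-3-methyloxiran-2-yl]-4-hydroxybut-2-ynoate
Conditions: methyl propiolate, LiN(SiMe3)2, THF, −78 °C; then 4, −78 °C; AcOH quench
Reagents that add atoms: methyl propiolate C#CC(=O)OC
Why: 1,2-addition of the lithium acetylide to the α,β-epoxy aldehyde under Felkin–Anh control (attack anti to the oxirane C–O bond) gives the anti epoxy alcohol, setting the carbinol that becomes C6 as (S).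

Step 5
Reactants: 5 methyl (4S)-4-[(2S,3R)-3-ethenyl-3-methyloxiran-2-yl]-4-hydroxybut-2-ynoate
Product: 8 [(5R)-5-[(2S,3R)-3-ethenyl-3-methyloxiran-2-yl]-2-oxo-4-(tributylstannyl)-2,5-dihydrofuran-3-yl]methyl acetate, via stannyl hydroxymethyl enoate 6 (not isolated), via stannyl hydroxymethyl butenolide 7 (not isolated)
Conditions: LiN(SiMe3)2 (1.0 equiv), THF, −78 °C; Bu3SnCu·SMe2 [from Bu3SnH, LiN(iPr)2, then CuBr·SMe2], −78 °C; CH2O (THF solution), −78 to −20 °C; Ac2O, DMAP (cat.), 0 °C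
Reagents that add atoms: tributyltin hydride CCCC[SnH](CCCC)CCCC; formaldehyde C=O; acetic anhydride CC(=O)OC(C)=O
Why: Proposed new method: a one-flask stannylcupration–formaldehyde aldol–lactonisation–acetylation in which syn addition of the monovalent stannylcopper puts tin on C7 and copper on C11, the copper allenolate/vinylcopper is hydroxymethylated on the side of tin (retentive trapping, and tin is the smaller C7 substituent), the ester is thereby left cis to the C6 alkoxide so that the butenolide closes by C6–O acyl substitution, and acetic anhydride caps the C13 alkoxide, C6 being retained; the closest known reactions are stannylcupration of alkynoates to (E)-β-stannyl enoates, cuprate addition–aldol trapping of ynoates and lactonisation of (Z)-γ-hydroxy enoates.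

Step 6
Reactants: 8 [(5R)-5-[(2S,3R)-3-ethenyl-3-methyloxiran-2-yl]-2-oxo-4-(tributylstannyl)-2,5-dihydrofuran-3-yl]methyl acetate
Product: 9 [(5R)-5-[(2S,3R)-3-ethenyl-3-methyloxiran-2-yl]-4-iodo-2-oxo-2,5-dihydrofuran-3-yl]methyl acetate
Conditions: I2 (1.05 equiv), CH2Cl2, 0 °C
Reagents that add atoms: iodine II
Why: Iododestannylation (electrophilic ipso substitution of the alkenyl–tin bond with retention) gives the β-iodobutenolide, the vinyl group being far less reactive towards iodine.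

Step 7
Reactants: 10 prop-2-yn-1-ol
Product: 12 (2Z)-2-(iodomethylidene)pent-4-en-1-ol, via allyl oxamagnesacycle 11 (not isolated)
Conditions: CH2=CHCH2MgBr (2.5 equiv), CuI (10 mol%), THF, −10 °C to rt; then I2, −40 to 0 °C
Reagents that add atoms: allylmagnesium bromide C=CC[Mg]Br; iodine II
Why: Copper-catalysed anti-carbomagnesiation of the propargylic alkoxide puts allyl on the internal carbon and leaves a chelated (Z)-alkenylmagnesium, which iodine cleaves with retention so that iodine (the future C2 side) is cis to CH2OH (C14) and trans to the allyl carbon (C9).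

Step 8
Reactants: 12 (2Z)-2-(iodomethylidene)pent-4-en-1-ol
Product: 13 tert-butyl{[(2Z)-2-(iodomethylidene)pent-4-en-1-yl]oxy}dimethylsilane
Conditions: TBSCl, imidazole, DMF, 0 °C to rt
Reagents that add atoms: tert-butyldimethylsilyl chloride CC(C)(C)[Si](C)(C)Cl
Why: Imidazole-assisted silylation protects the C14 hydroxyl until the penultimate step.

Step 9
Reactants: 13 tert-butyl{[(2Z)-2-(iodomethylidene)pent-4-en-1-yl]oxy}dimethylsilane
Product: 14 (3Z)-3-({[tert-butyl(dimethyl)silyl]oxy}methyl)-4-iodobut-3-enal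
Conditions: O3, CH2Cl2, −78 °C (stopped at first excess); then PPh3, −78 °C to rt
Reagents that add atoms: ozone [O-][O+]=O
Why: Ozonolysis with reductive work-up cleaves the monosubstituted olefin in preference to the electron-poor iodoalkene and unmasks the C8 aldehyde.

Step 10
Reactants: 14 (3Z)-3-({[tert-butyl(dimethyl)silyl]oxy}methyl)-4-iodobut-3-enal
Product: 15 (3Z)-3-({[tert-butyl(dimethyl)silyl]oxy}methyl)hexa-3,5-dienal
Conditions: tributyl(vinyl)stannane, Pd2(dba)3 (2.5 mol%), AsPh3 (20 mol%), CuI (10 mol%), DMF, rt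
Reagents that add atoms: tributyl(vinyl)stannane C=C[Sn](CCCC)(CCCC)CCCC
Why: Stille coupling of the alkenyl iodide proceeds with retention, so the new vinyl carbon (C2) is trans to C9 as the ring olefin requires.

Step 11
Reactants: 9 [(5R)-5-[(2S,3R)-3-ethenyl-3-methyloxiran-2-yl]-4-iodo-2-oxo-2,5-dihydrofuran-3-yl]methyl acetate; 15 (3Z)-3-({[tert-butyl(dimethyl)silyl]oxy}methyl)hexa-3,5-dienal
Product: 16 [(5S)-4-[(1S,3Z)-3-({[tert-butyl(dimethyl)silyl]oxy}methyl)-1-hydroxyhexa-3,5-dien-1-yl]-5-[(2S,3R)-3-ethenyl-3-methyloxiran-2-yl]-2-oxo-2,5-dihydrofuran-3-yl]methyl acetate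
Conditions: CrCl2 (4 equiv), NiCl2 (1 mol%), chiral (R)-oxazoline–arylsulfonamide ligand (4.4 equiv), Et3N, THF, rt; aqueous work-up
Reagents that add atoms: none
Why: Nozaki–Hiyama–Kishi coupling, in which zerovalent nickel inserts into the activated alkenyl C–I bond, transmetallation gives an alkenyl trivalent-chromium species that adds only to the aldehyde, and the chiral ligand on chromium controls the aldehyde face to give the (8S)-carbinol (the lactone carbon label changes from R to S only because iodine is replaced by carbon).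

Step 12
Reactants: 16 [(5S)-4-[(1S,3Z)-3-({[tert-butyl(dimethyl)silyl]oxy}methyl)-1-hydroxyhexa-3,5-dien-1-yl]-5-[(2S,3R)-3-ethenyl-3-methyloxiran-2-yl]-2-oxo-2,5-dihydrofuran-3-yl]methyl acetate; 17 (2R)-2-methylbutanoic acid
Product: 18 (1S,3Z)-1-[(2S)-4-(acetoxymethyl)-2-[(2S,3R)-3-ethenyl-3-methyloxiran-2-yl]-5-oxo-2,5-dihydrofuran-3-yl]-3-({[tert-butyl(dimethyl)silyl]oxy}methyl)hexa-3,5-dien-1-yl (2R)-2-methylbutanoate
Conditions: N,N′-diisopropylcarbodiimide, DMAP (10 mol%), CH2Cl2, 0 °C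
Reagents that add atoms: none
Why: Steglich esterification (carbodiimide activation, DMAP acyl transfer) acylates the only free hydroxyl with retention at C8 and, at 0 °C, without epimerising the α-centre of the acid.

Step 13
Reactants: 18 (1S,3Z)-1-[(2S)-4-(acetoxymethyl)-2-[(2S,3R)-3-ethenyl-3-methyloxiran-2-yl]-5-oxo-2,5-dihydrofuran-3-yl]-3-({[tert-butyl(dimethyl)silyl]oxy}methyl)hexa-3,5-dien-1-yl (2R)-2-methylbutanoate
Product: 19 (4R,5S,6S,8S)-13-acetoxy-14-[(tert-butyldimethylsilyl)oxy]-4,5-epoxy-8-[(2R)-2-methylbutanoyloxy]germacra-1(10),2Z,7(11)-trien-12,6-olide (C9 and C2 trans across C1=C10)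
Conditions: second-generation Grubbs catalyst RuCl2(=CHPh)(H2IMes)(PCy3) (15 mol%), toluene (0.5 mM), 80 °C, N2 sparge
Reagents that add atoms: none
Why: Ring-closing metathesis between the vinyl oxirane and the diene terminus releases ethene and closes the ten-membered carbocycle, where ring strain enforces the Z geometry of the new C2=C3 bond and the preset C1=C10 geometry is kept.

Step 14
Reactants: 19 (4R,5S,6S,8S)-13-acetoxy-14-[(tert-butyldimethylsilyl)oxy]-4,5-epoxy-8-[(2R)-2-methylbutanoyloxy]germacra-1(10),2Z,7(11)-trien-12,6-olide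
Product: 20 (4R,5S,6S,8S)-13-acetoxy-4,5-epoxy-14-hydroxy-8-[(2R)-2-methylbutanoyloxy]germacra-1(10),2Z,7(11)-trien-12,6-olide
Conditions: HF·pyridine, pyridine, THF, 0 °C
Reagents that add atoms: none
Why: Fluoride-mediated Si–O cleavage under pyridine buffering frees the C14 allylic alcohol without opening the oxirane or triggering elimination at the acidic C6–H.

Step 15
Reactants: 20 (4R,5S,6S,8S)-13-acetoxy-4,5-epoxy-14-hydroxy-8-[(2R)-2-methylbutanoyloxy]germacra-1(10),2Z,7(11)-trien-12,6-olide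
Product: 21 (1R,4R,5S,6S,8S,10S)-13-acetoxy-1,10:4,5-diepoxy-14-hydroxy-8-[(2R)-2-methylbutanoyloxy]germacra-2Z,7(11)-dien-12,6-olide (target CNP0108300.1)
Conditions: Ti(OiPr)4 (20 mol%), L-(+)-diisopropyl tartrate (24 mol%), t-BuOOH, 4 Å MS, CH2Cl2, −20 °C
Reagents that add atoms: tert-butyl hydroperoxide CC(C)(C)OO
Why: Hydroxyl-directed Sharpless asymmetric epoxidation oxidises only the C1=C10 olefin of the C14 allylic alcohol, and L-(+)-tartrate, acting on the exposed outer face of the ring olefin, sets C10 (S) and C1 (R), the trans-oxirane geometry following from the olefin.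

**Compound list**

1 | (2Z)-3-methylpent-2-en-4-yn-1-ol | C#C/C(C)=C\CO | starting material
2 | (2Z)-3-methylpenta-2,4-dien-1-ol | C=C/C(C)=C\CO | intermediate
3 | [(2S,3R)-3-ethenyl-3-methyloxiran-2-yl]methanol | C=C[C@@]1(C)O[C@H]1CO | intermediate
4 | (2R,3R)-3-ethenyl-3-methyloxirane-2-carbaldehyde | C=C[C@@]1(C)O[C@H]1C=O | intermediate
5 | methyl (4S)-4-[(2S,3R)-3-ethenyl-3-methyloxiran-2-yl]-4-hydroxybut-2-ynoate | C=C[C@@]1(C)O[C@H]1[C@@H](O)C#CC(=O)OC | intermediate
6 | methyl (2E,4R)-4-[(2S,3R)-3-ethenyl-3-methyloxiran-2-yl]-4-hydroxy-2-(hydroxymethyl)-3-(tributylstannyl)but-2-enoate (present as its alkoxide) | C=C[C@@]1(C)O[C@H]1[C@@H](O)/C([Sn](CCCC)(CCCC)CCCC)=C(/CO)C(=O)OC | intermediate (not isolated)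
7 | (5R)-5-[(2S,3R)-3-ethenyl-3-methyloxiran-2-yl]-3-(hydroxymethyl)-4-(tributylstannyl)furan-2(5H)-one (present as its alkoxide) | C=C[C@@]1(C)O[C@H]1[C@H]1OC(=O)C(CO)=C1[Sn](CCCC)(CCCC)CCCC | intermediate (not isolated)
8 | [(5R)-5-[(2S,3R)-3-ethenyl-3-methyloxiran-2-yl]-2-oxo-4-(tributylstannyl)-2,5-dihydrofuran-3-yl]methyl acetate | C=C[C@@]1(C)O[C@H]1[C@H]1OC(=O)C(COC(C)=O)=C1[Sn](CCCC)(CCCC)CCCC | intermediate
9 | [(5R)-5-[(2S,3R)-3-ethenyl-3-methyloxiran-2-yl]-4-iodo-2-oxo-2,5-dihydrofuran-3-yl]methyl acetate | C=C[C@@]1(C)O[C@H]1[C@H]1OC(=O)C(COC(C)=O)=C1I | intermediate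
10 | prop-2-yn-1-ol | C#CCO | starting material
11 | 4-(prop-2-en-1-yl)-2,5-dihydro-1,2-oxamagnesole (chelated alkenylmagnesium alkoxide) | C=CCC1=C[Mg]OC1 | intermediate (not isolated)
12 | (2Z)-2-(iodomethylidene)pent-4-en-1-ol | I/C=C(\CO)CC=C | intermediate
13 | tert-butyl{[(2Z)-2-(iodomethylidene)pent-4-en-1-yl]oxy}dimethylsilane | I/C=C(\CO[Si](C)(C)C(C)(C)C)CC=C | intermediate
14 | (3Z)-3-({[tert-butyl(dimethyl)silyl]oxy}methyl)-4-iodobut-3-enal | I/C=C(\CO[Si](C)(C)C(C)(C)C)CC=O | intermediate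
15 | (3Z)-3-({[tert-butyl(dimethyl)silyl]oxy}methyl)hexa-3,5-dienal | C=C/C=C(\CO[Si](C)(C)C(C)(C)C)CC=O | intermediate
16 | [(5S)-4-[(1S,3Z)-3-({[tert-butyl(dimethyl)silyl]oxy}methyl)-1-hydroxyhexa-3,5-dien-1-yl]-5-[(2S,3R)-3-ethenyl-3-methyloxiran-2-yl]-2-oxo-2,5-dihydrofuran-3-yl]methyl acetate | C=C/C=C(\CO[Si](C)(C)C(C)(C)C)C[C@H](O)C1=C(COC(C)=O)C(=O)O[C@@H]1[C@@H]1O[C@]1(C)C=C | intermediate
17 | (2R)-2-methylbutanoic acid | CC[C@@H](C)C(=O)O | starting material
18 | (1S,3Z)-1-[(2S)-4-(acetoxymethyl)-2-[(2S,3R)-3-ethenyl-3-methyloxiran-2-yl]-5-oxo-2,5-dihydrofuran-3-yl]-3-({[tert-butyl(dimethyl)silyl]oxy}methyl)hexa-3,5-dien-1-yl (2R)-2-methylbutanoate | C=C/C=C(\CO[Si](C)(C)C(C)(C)C)C[C@H](OC(=O)[C@H](C)CC)C1=C(COC(C)=O)C(=O)O[C@@H]1[C@@H]1O[C@]1(C)C=C | intermediate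
19 | (4R,5S,6S,8S)-13-acetoxy-14-[(tert-butyldimethylsilyl)oxy]-4,5-epoxy-8-[(2R)-2-methylbutanoyloxy]germacra-1(10),2Z,7(11)-trien-12,6-olide (C9/C2 trans across C1=C10) | CC[C@@H](C)C(=O)O[C@H]1C/C(CO[Si](C)(C)C(C)(C)C)=C/C=C\[C@@]2(C)O[C@H]2[C@H]2OC(=O)C(COC(C)=O)=C12 | intermediate
20 | (4R,5S,6S,8S)-13-acetoxy-4,5-epoxy-14-hydroxy-8-[(2R)-2-methylbutanoyloxy]germacra-1(10),2Z,7(11)-trien-12,6-olide | CC[C@@H](C)C(=O)O[C@H]1C/C(CO)=C/C=C\[C@@]2(C)O[C@H]2[C@H]2OC(=O)C(COC(C)=O)=C12 | intermediate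
21 | (1R,4R,5S,6S,8S,10S)-13-acetoxy-1,10:4,5-diepoxy-14-hydroxy-8-[(2R)-2-methylbutanoyloxy]germacra-2Z,7(11)-dien-12,6-olide | CC[C@@H](C)C(=O)O[C@H]1C[C@@]2(CO)O[C@@H]2/C=C\[C@@]2(C)O[C@H]2[C@H]2OC(=O)C(COC(C)=O)=C12 | target

**Totals and risks**

Total step count: 15. Longest linear sequence: 11 steps (steps 1–6, then 11–15); the second branch (steps 7–10) joins at step 11.

The three steps most likely to fail are steps 5, 11 and 13.

Step 5 (the proposed new cascade). The stannylcopper may attack the vinyl oxirane in an SN2′ sense, the copper intermediate may be protonated instead of hydroxymethylated, or olefin geometry may leak before ring closure. The fallback uses known chemistry only and sets out from aldehyde 4. Seyferth–Gilbert homologation with dimethyl (1-diazo-2-oxopropyl)phosphonate (K2CO3, MeOH) gives the alkyne (2S,3R)-3-ethenyl-2-ethynyl-3-methyloxirane F1. CuI-catalysed coupling of this terminal alkyne with methyl 3-acetoxy-2-diazopropanoate (i-Pr2NEt, MeCN) gives the 2,3-allenoate methyl 2-(acetoxymethyl)-4-[(2S,3R)-3-ethenyl-3-methyloxiran-2-yl]buta-2,3-dienoate F2. Iodolactonisation of the allenoate (I2, MeCN–H2O) then closes the butenolide through the C6–O bond with axis-to-centre chirality transfer and places iodine on C7. The C6 epimer that comes from the other allene epimer is removed by chromatography, and the route is rejoined at iodide 9.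

Step 11. Addition of the hindered alkenylchromium may be slow with the chiral ligand, and control of the C8 face may be poor. The fallback sets out from 9 and 15 and moves the stereocontrol to a ketone reduction. Ligand-free coupling (CrCl2, NiCl2 cat., DMSO) gives 16 mixed with its C8 epimer [(5S)-4-[(1R,3Z)-3-({[tert-butyl(dimethyl)silyl]oxy}methyl)-1-hydroxyhexa-3,5-dien-1-yl]-5-[(2S,3R)-3-ethenyl-3-methyloxiran-2-yl]-2-oxo-2,5-dihydrofuran-3-yl]methyl acetate F3. Dess–Martin oxidation of the mixture gives the ketone [(5S)-4-[(3Z)-3-({[tert-butyl(dimethyl)silyl]oxy}methyl)hexa-3,5-dienoyl]-5-[(2S,3R)-3-ethenyl-3-methyloxiran-2-yl]-2-oxo-2,5-dihydrofuran-3-yl]methyl acetate F4. Reduction with the (R)-methyl oxazaborolidine (CBS) catalyst and catecholborane at −78 °C then returns the single (8S)-alcohol 16.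

Step 13. Both olefin termini are sluggish (a vinyl group on a quaternary oxirane carbon and a diene terminus) and ten-membered closure competes with dimerisation. The fallback sets out from 9 and 15 and closes the ring by carbonyl addition instead of metathesis. Z-selective cross-metathesis with a cyclometalated nitrato ruthenium catalyst, Ru(κ2-NO3)(=CH-C6H4-2-OiPr)(C,C-chelating N-adamantyl-N′-aryl imidazolinylidene), links the two vinyl groups to the seco iodo aldehyde [(5R)-5-[(2S,3R)-3-[(1Z,3Z)-4-({[tert-butyl(dimethyl)silyl]oxy}methyl)-6-oxohexa-1,3-dien-1-yl]-3-methyloxiran-2-yl]-4-iodo-2-oxo-2,5-dihydrofuran-3-yl]methyl acetate F5. Intramolecular Ni/Cr coupling at high dilution (CrCl2, NiCl2 cat., the same chiral ligand) forms C7–C8 and gives the macrocyclic alcohol (4R,5S,6S,8S)-13-acetoxy-14-[(tert-butyldimethylsilyl)oxy]-4,5-epoxy-8-hydroxygermacra-1(10),2Z,7(11)-trien-12,6-olide F6. Steglich esterification with 17 then rejoins the route at 19.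

Further compounds
F1 | step 5 | (2S,3R)-3-ethenyl-2-ethynyl-3-methyloxirane | C=C[C@@]1(C)O[C@H]1C#C
F2 | step 5 | methyl 2-(acetoxymethyl)-4-[(2S,3R)-3-ethenyl-3-methyloxiran-2-yl]buta-2,3-dienoate (allene axis formed as a mixture) | C=C[C@@]1(C)O[C@H]1C=C=C(COC(C)=O)C(=O)OC
F3 | step 11 | [(5S)-4-[(1R,3Z)-3-({[tert-butyl(dimethyl)silyl]oxy}methyl)-1-hydroxyhexa-3,5-dien-1-yl]-5-[(2S,3R)-3-ethenyl-3-methyloxiran-2-yl]-2-oxo-2,5-dihydrofuran-3-yl]methyl acetate | C=C/C=C(\CO[Si](C)(C)C(C)(C)C)C[C@@H](O)C1=C(COC(C)=O)C(=O)O[C@@H]1[C@@H]1O[C@]1(C)C=C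
F4 | step 11 | [(5S)-4-[(3Z)-3-({[tert-butyl(dimethyl)silyl]oxy}methyl)hexa-3,5-dienoyl]-5-[(2S,3R)-3-ethenyl-3-methyloxiran-2-yl]-2-oxo-2,5-dihydrofuran-3-yl]methyl acetate | C=C/C=C(\CO[Si](C)(C)C(C)(C)C)CC(=O)C1=C(COC(C)=O)C(=O)O[C@@H]1[C@@H]1O[C@]1(C)C=C
F5 | step 13 | [(5R)-5-[(2S,3R)-3-[(1Z,3Z)-4-({[tert-butyl(dimethyl)silyl]oxy}methyl)-6-oxohexa-1,3-dien-1-yl]-3-methyloxiran-2-yl]-4-iodo-2-oxo-2,5-dihydrofuran-3-yl]methyl acetate | O=CC/C(CO[Si](C)(C)C(C)(C)C)=C/C=C\[C@@]1(C)O[C@H]1[C@H]1OC(=O)C(COC(C)=O)=C1I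
F6 | step 13 | (4R,5S,6S,8S)-13-acetoxy-14-[(tert-butyldimethylsilyl)oxy]-4,5-epoxy-8-hydroxygermacra-1(10),2Z,7(11)-trien-12,6-olide | O[C@H]1C/C(CO[Si](C)(C)C(C)(C)C)=C/C=C\[C@@]2(C)O[C@H]2[C@H]2OC(=O)C(COC(C)=O)=C12
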